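**Retrosynthetic overview**
1. Target ⇐ veratroylation of the C6 alcohol ⇐ hydroxyl-directed reduction of a trans-fused bicyclo[5.3.0]dec-8-en-6-one that already carries both acetates and the C4 carbinol.
2. 6-Ketone ⇐ cis-fused bicyclo[4.4.0]decene 5-mesylate-4,6-diol by a pinacol-type 1,2-shift of C1 from C6 to C5: the cyclohexane C1–C6 loses C6 and becomes five-membered ring A, while the cyclohexene C1/C6–C10 takes up C5 and becomes seven-membered ring B.
3. Enabling feature: the oxygenated C6 of ring B is bonded to ring-fusion C5, which lies between quaternary C1 and the C4 carbinol of ring A; a C6 carbonyl next to the C1–C5 bond is the retron of this shift, and the cis C4/C5/C6 triol of the precursor comes from one osmylation.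
4. Cis-decalin ⇐ OH-directed dihydroxylation, ring-closing metathesis (C8=C9), chelation-controlled methallylation at C6, Saegusa oxidation, CBS desymmetrisation (C1, C2) and Pd-catalysed alkoxyallene addition (C10) on 5-isopropyl-2-methylcyclohexane-1,3-dione.
5. Ring order: cyclohexane C1–C6 (from the dione) → second six-membered ring by metathesis → both rings resized together in the key step (6/6 → 5/7).

Key step: step 14

Remark: the daucane numbering of the target is used for every intermediate (C1 quaternary C–CH3, C2 CH–OAc, C3 CH2, C4 C(OH)iPr, C5 ring-fusion CH, C6 CH–O-aroyl, C7 CH2, C8 C(CH3)=, C9 =CH, C10 CH–OAc); β is the face of the C1 methyl group.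
Remark: the enantiomer of the Trost ligand that gives the (10R) ether in step 4 is the one used.

**Step 1**
Reactants: 1 prop-2-yn-1-ol; 2 4-methoxybenzyl chloride
Product: 3 4-methoxybenzyl prop-2-ynyl ether
Conditions: NaH, Bu4NI (cat.), THF, 0 °C → rt
Reagents that add atoms: none
Why: Williamson ether synthesis (SN2 displacement of the benzylic chloride by the sodium alkoxide); no stereocentre is formed.

**Step 2**
Reactants: 3 4-methoxybenzyl prop-2-ynyl ether
Product: 4 (4-methoxybenzyloxy)allene
Conditions: KOtBu (0.3 equiv), THF, rt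
Reagents that add atoms: none
Why: Base-catalysed propargyl-to-allenyl ether isomerisation (prototropic shift), which should stop at the alkoxyallene; no stereocentre.

**Step 3**
Reactants: 5 5-isopropylcyclohexane-1,3-dione
Product: 6 5-isopropyl-2-methylcyclohexane-1,3-dione
Conditions: MeI, NaOH, H2O–dioxane, 60 °C
Reagents that add atoms: iodomethane, CI
Why: C-Alkylation of the cyclic 1,3-dione enolate in water, the classical route to 2-methylcyclohexane-1,3-diones; C1 stays enolisable, so no fixed stereocentre results.

**Step 4**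
Reactants: 6 5-isopropyl-2-methylcyclohexane-1,3-dione; 4 (4-methoxybenzyloxy)allene
Product: 7 2-[(1R)-1-(4-methoxybenzyloxy)prop-2-enyl]-5-isopropyl-2-methylcyclohexane-1,3-dione, alkoxyallyl group cis to isopropyl
Conditions: Pd2(dba)3·CHCl3 (2.5 mol %), DACH-phenyl Trost ligand (6 mol %, enantiomer chosen for the C10 configuration of 7), PhCO2H (10 mol %), CH2Cl2, rt
Reagents that add atoms: none
Why: Palladium-catalysed asymmetric addition of a 1,3-dicarbonyl pronucleophile to an alkoxyallene (Trost hydrocarbonation) through an alkoxy-substituted π-allylpalladium complex attacked at its oxygen-bearing terminus; the ligand sets C10 (R), and the electrophile should enter axially at C1, cis to the equatorial isopropyl group (any trans ring isomer is removed after step 5).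

**Step 5**
Reactants: 7 alkoxyallyl dione
Product: 8 (2S)-hydroxy ketone: 3-hydroxy-2-[(1R)-1-(4-methoxybenzyloxy)prop-2-enyl]-5-isopropyl-2-methylcyclohexanone, OH cis to the alkoxyallyl group and trans to methyl (2α-OH, C6 ketone)
Conditions: (R)-2-methyl-CBS-oxazaborolidine (20 mol %), catecholborane (1.1 equiv), toluene, −78 °C
Reagents that add atoms: none
Why: Corey–Bakshi–Shibata desymmetrising reduction: hydride should add anti to the axial alkoxyallyl group at either carbonyl, and the catalyst selects the carbonyl whose open face gives the (S)-carbinol, so C2 (OH trans to methyl) and quaternary C1 are set together, while catecholborane at low temperature spares the vinyl group.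

**Step 6**
Reactants: 8 hydroxy ketone
Product: 9 bis(trimethylsilyl) derivative of 8 (C2 O-silyl ether and C5=C6 silyl enol ether)
Conditions: TMSCl, LiN(iPr)2 (LDA, 2.3 equiv), THF, −78 °C
Reagents that add atoms: chlorotrimethylsilane, C[Si](C)(C)Cl
Why: O-Silylation of the alcohol and kinetic enolate trapping (silyl enol ether formation); C5 is the only enolisable α-carbon because C1 is quaternary, and no stereocentre changes.

**Step 7**
Reactants: 9 bis(trimethylsilyl) derivative
Product: 11 cyclohexenone with C6 ketone and C4=C5 alkene bearing isopropyl on C4 (2α-OH; C1 with β-methyl and α-(1R)-1-(4-methoxybenzyloxy)allyl), via silyl-protected enone 10 (not isolated)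
Conditions: Pd(OAc)2 (1.05 equiv), MeCN, rt; then 1 M HCl, THF, 0 °C
Reagents that add atoms: none
Why: Saegusa–Ito oxidation (palladium enolate, β-hydride elimination from C4) gives the β-isopropyl enone and erases the C4 stereocentre, so both ring isomers converge; dilute acid then cleaves the silyl ether.

**Step 8**
Reactants: 11 hydroxy enone; 12 2-methylallylmagnesium chloride
Product: 13 tertiary alcohol: 6β-hydroxy-6α-(2-methylallyl) adduct of 11 (2α-OH, C4=C5 retained)
Conditions: MgBr2·OEt2, CH2Cl2, −78 °C; then 12 (3 equiv, THF), −78 → −40 °C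
Reagents that add atoms: none
Why: 1,2-Addition of an allylic Grignard reagent to the enone under chelation control: magnesium bridging the C10 ether oxygen and the C6 carbonyl holds the alkoxyallyl group in the carbonyl plane and the C1 methyl perpendicular to it, so the nucleophile should enter anti to methyl, on the face of the C2 magnesium alkoxide, giving the 6β-hydroxyl (cis to methyl) with the methallyl group cis to the C10 chain.

**Step 9**
Reactants: 13 tertiary alcohol
Product: 14 cis-fused bicyclo[4.4.0]decadiene diol (C4=C5 and C8=C9; 1β-Me, 2α-OH, 4-iPr, 6β-OH at the ring fusion, 8-Me, 10α-O-(4-methoxybenzyl))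
Conditions: second-generation Grubbs catalyst [RuCl2(=CHPh)(H2IMes)(PCy3)] (5 mol %), CH2Cl2, 40 °C
Reagents that add atoms: none
Why: Ring-closing olefin metathesis between the vinyl group and the 1,1-disubstituted methallyl alkene, both α on the C1–C6 ring, closes the second six-membered ring as a cis-fused cyclohexene with the trisubstituted C8=C9 bond; no stereocentre is formed.

**Step 10**
Reactants: 14 bicyclic diol
Product: 15 triol (2α-OH, 6β-OH, 10α-OH)
Conditions: DDQ, CH2Cl2–pH 7 buffer, 0 °C
Reagents that add atoms: none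
Why: Oxidative cleavage of the 4-methoxybenzyl ether (hydride abstraction by DDQ, hydrolysis of the oxocarbenium ion) should free the C10 allylic alcohol without touching the alkenes or the tertiary alcohol; configuration unchanged.

**Step 11**
Reactants: 15 triol
Product: 16 2α,10α-diacetate with free tertiary 6β-OH
Conditions: Ac2O, pyridine, DMAP (cat.), CH2Cl2, 0 °C → rt
Reagents that add atoms: acetic anhydride, CC(=O)OC(C)=O
Why: DMAP-catalysed acylation should esterify the two secondary hydroxyls and leave the hindered tertiary 6-OH free as directing group and later migration origin; no stereocentre changes.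

**Step 12**
Reactants: 16 diacetate
Product: 18 4β,5β,6β-triol 2α,10α-diacetate (4α-isopropyl), via cyclic osmate ester 17 (not isolated)
Conditions: OsO4 (1.05 equiv), TMEDA (1.1 equiv), CH2Cl2, −78 °C; then aq. NaHSO3, THF, 40 °C
Reagents that add atoms: osmium tetroxide, O=[Os](=O)(=O)=O
Why: Hydrogen-bond-directed dihydroxylation (Donohoe conditions): the OsO4–TMEDA complex is held by the allylic tertiary 6β-OH and should add to the C4=C5 alkene on the β face, which is also the convex face of the cis-fused bicycle, in preference to the C8=C9 alkene, setting 4β-OH/4α-isopropyl and 5β-OH in one syn addition.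

**Step 13**
Reactants: 18 triol diacetate
Product: 19 5β-mesylate (4β-OH and 6β-OH free)
Conditions: MsCl, pyridine, DMAP (cat.), CH2Cl2, 0 °C
Reagents that add atoms: methanesulfonyl chloride, CS(=O)(=O)Cl
Why: Sulfonylation of the only secondary hydroxyl (equatorial C5–OH) while both tertiary hydroxyls stay free; no stereocentre changes.

**Step 14**
Reactants: 19 5β-mesylate
Product: 20 2α,10α-diacetoxy-4β-hydroxy-5α-H-dauc-8-en-6-one (trans-fused bicyclo[5.3.0]decenone)
Conditions: Et3Al (4 equiv), CH2Cl2, −78 → −20 °C; aq. KNaC4H4O6 work-up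
Reagents that add atoms: none
Why: Triethylaluminium converts the two tertiary hydroxyls into aluminium alkoxides and activates the mesylate, and in the chair that places isopropyl, the C2 acetoxy group, the C1 methyl and the mesylate all equatorial the C5–O bond is antiperiplanar to the C1–C6 ring-fusion bond, so C1 should shift from C6 to C5 while the C6 alkoxide collapses to the ketone (pinacol-type, i.e. semipinacol, 1,2-alkyl shift). The closest known reaction type is the rearrangement of decalin-1,2-diol monosulfonates to hydroazulenones, run here under Tsuchihashi–Suzuki organoaluminium conditions for β-mesyloxy alcohols. Five-membered ring A is closed by the 1,2-shift itself, as a ring contraction of the C1–C6 cyclohexane that expels C6, and seven-membered ring B arises in the same event as a one-carbon ring expansion of the cyclohexene by insertion of C5 between C1 and C6. The only stereocentre made is C5: C1 arrives with retention on the side opposite the departing mesylate (inversion at C5), so the cis relation of 6-OH, 5-OMs and the C1 methyl in the cis-decalin is translated into the trans ring fusion (5α-H), while C1, C2, C4 and C10 are carried through unchanged. The step needs migration of C1 and not of C3 (also antiperiplanar and backed by the C4 alkoxide), which should be secured by the much higher migratory aptitude of the fully substituted C1 and by relief of the vicinal crowding at C1/C6; the low temperature and the aluminium aldolate should protect the β-hydroxy ketone from retro-aldol cleavage and the β,γ-alkene from moving into conjugation.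

**Step 15**
Reactants: 20 hydroazulenone
Product: 21 2α,10α-diacetoxy-dauc-8-ene-4β,6α-diol
Conditions: Me4NBH(OAc)3, MeCN–AcOH, −30 °C
Reagents that add atoms: none
Why: Evans–Saksena hydroxyl-directed reduction: the acetoxyborohydride bound to the tertiary 4β-OH should deliver hydride intramolecularly to the β face of the C6 carbonyl, giving the 6α-alcohol (1,3-anti to 4-OH) and leaving the acetates intact.

**Step 16**
Reactants: 21 diol; 22 3,4-dimethoxybenzoyl chloride
Product: 23 target, 2α,10α-diacetoxy-6α-(3,4-dimethoxybenzoyloxy)-dauc-8-en-4β-ol (CNP0320758.1)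
Conditions: Et3N, DMAP (cat.), CH2Cl2, 0 °C → rt
Reagents that add atoms: none
Why: DMAP-catalysed acylation of the single secondary hydroxyl; the tertiary 4-OH should not react, and no stereocentre is touched.

**Compound list**
1 | prop-2-yn-1-ol | C#CCO | starting material
2 | 4-methoxybenzyl chloride | COc1ccc(CCl)cc1 | starting material
3 | 4-methoxybenzyl prop-2-ynyl ether | C#CCOCc1ccc(OC)cc1 | intermediate
4 | (4-methoxybenzyloxy)allene | C=C=COCc1ccc(OC)cc1 | intermediate
5 | 5-isopropylcyclohexane-1,3-dione | CC(C)C1CC(=O)CC(=O)C1 | starting material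
6 | 5-isopropyl-2-methylcyclohexane-1,3-dione | CC(C)C1CC(=O)C(C)C(=O)C1 | intermediate
7 | 2-[(1R)-1-(4-methoxybenzyloxy)prop-2-enyl]-5-isopropyl-2-methylcyclohexane-1,3-dione, alkoxyallyl cis to isopropyl | C=C[C@@H](OCc1ccc(OC)cc1)[C@@]1(C)C(=O)C[C@@H](C(C)C)CC1=O | intermediate
8 | (2S)-hydroxy ketone, OH cis to the alkoxyallyl group and trans to methyl | C=C[C@@H](OCc1ccc(OC)cc1)[C@@]1(C)[C@@H](O)C[C@@H](C(C)C)CC1=O | intermediate
9 | bis(trimethylsilyl) derivative of 8 (C2 silyl ether, C5=C6 silyl enol ether) | C=C[C@@H](OCc1ccc(OC)cc1)[C@@]1(C)[C@@H](O[Si](C)(C)C)C[C@@H](C(C)C)C=C1O[Si](C)(C)C | intermediate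
10 | C2 O-trimethylsilyl ether of enone 11 | C=C[C@@H](OCc1ccc(OC)cc1)[C@@]1(C)[C@@H](O[Si](C)(C)C)CC(C(C)C)=CC1=O | intermediate
11 | cyclohexenone (C6 ketone, C4=C5, 4-isopropyl, 2α-OH, 1β-Me, 1α-alkoxyallyl) | C=C[C@@H](OCc1ccc(OC)cc1)[C@@]1(C)[C@@H](O)CC(C(C)C)=CC1=O | intermediate
12 | 2-methylallylmagnesium chloride | CC(=C)C[Mg]Cl | starting material
13 | 6β-hydroxy-6α-(2-methylallyl) adduct (2α-OH) | C=C[C@@H](OCc1ccc(OC)cc1)[C@@]1(C)[C@@H](O)CC(C(C)C)=C[C@@]1(O)CC(C)=C | intermediate
14 | cis-fused bicyclo[4.4.0]decadiene diol, 10α-O-(4-methoxybenzyl) | O[C@]12CC(C)=C[C@@H](OCc3ccc(OC)cc3)[C@@]1(C)[C@@H](O)CC(C(C)C)=C2 | intermediate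
15 | triol (2α, 6β, 10α) | O[C@]12CC(C)=C[C@@H](O)[C@@]1(C)[C@@H](O)CC(C(C)C)=C2 | intermediate
16 | 2α,10α-diacetate, 6β-OH | O[C@]12CC(C)=C[C@@H](OC(C)=O)[C@@]1(C)[C@@H](OC(C)=O)CC(C(C)C)=C2 | intermediate
17 | cyclic 4β,5β-osmate ester of 16 (TMEDA-ligated in the flask; drawn without the diamine) | O[C@]12CC(C)=C[C@@H](OC(C)=O)[C@@]1(C)[C@@H](OC(C)=O)C[C@@](O[Os]3(=O)=O)(C(C)C)[C@@H]2O3 | intermediate
18 | 4β,5β,6β-triol 2α,10α-diacetate | O[C@]12CC(C)=C[C@@H](OC(C)=O)[C@@]1(C)[C@@H](OC(C)=O)C[C@@](O)(C(C)C)[C@@H]2O | intermediate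
19 | 5β-mesylate of 18 | O[C@]12CC(C)=C[C@@H](OC(C)=O)[C@@]1(C)[C@@H](OC(C)=O)C[C@@](O)(C(C)C)[C@@H]2OS(C)(=O)=O | intermediate
20 | 2α,10α-diacetoxy-4β-hydroxy-5α-H-dauc-8-en-6-one | O=C1CC(C)=C[C@@H](OC(C)=O)[C@@]2(C)[C@@H](OC(C)=O)C[C@@](O)(C(C)C)[C@H]12 | intermediate
21 | 2α,10α-diacetoxy-dauc-8-ene-4β,6α-diol | O[C@H]1CC(C)=C[C@@H](OC(C)=O)[C@@]2(C)[C@@H](OC(C)=O)C[C@@](O)(C(C)C)[C@H]12 | intermediate
22 | 3,4-dimethoxybenzoyl chloride | COc1ccc(C(Cl)=O)cc1OC | starting material
23 | CNP0320758.1 | COc1ccc(C(=O)O[C@H]2CC(C)=C[C@@H](OC(C)=O)[C@@]3(C)[C@@H](OC(C)=O)C[C@@](O)(C(C)C)[C@H]23)cc1OC | target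

**Totals and risks**
Total step count: 16. Longest linear sequence: 15 steps (steps 1, 2 and 4–16).

Steps most likely to fail:

Step 14. The free β-hydroxy ketone may open by retro-aldol cleavage or dehydrate under the aluminium alkoxide conditions, and the aluminium reagent may transfer ethyl or hydride to the new ketone or attack the acetates. The fallback sets out from 19 and first caps both tertiary hydroxyls (TMSOTf, 2,6-lutidine, CH2Cl2, −78 °C) to give the bis(trimethylsilyl) ether of the mesylate F1. The same 1,2-shift is then triggered with Et2AlCl at −78 °C, now with the C6 silyl ether oxygen as the electron donor, and should give the C4 O-trimethylsilyl ether of the ketone F2, which cannot undergo retro-aldol cleavage. HF·pyridine in THF removes the silyl group, and the route is rejoined at 20.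

Step 8. The intermolecular addition may show poor facial selectivity, with the Grignard reagent entering anti to the larger alkoxyallyl group instead of anti to methyl and giving the 6α-alcohol. The fallback sets out from 11 and uses a temporary silicon tether: silylation of the C2 hydroxyl with chloro(dimethyl)(2-methylallyl)silane (imidazole, DMF) gives the C2 dimethyl(2-methylallyl)silyl ether F3. BF3·OEt2 (CH2Cl2, −78 °C) should then transfer the methallyl group from silicon to the α face of the C6 carbonyl in an intramolecular SE2′ allylsilane addition. Work-up with K2CO3 in aqueous methanol cleaves the Si–O bond, and the route is rejoined at 13.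

Step 12. Osmylation of the ring-B-precursor C8=C9 alkene (homoallylic to the directing hydroxyl) may compete with the directed reaction at C4=C5. The fallback sets out from 13 and oxidises before that alkene exists:
- Selective acetylation of the C2 hydroxyl (Ac2O, pyridine, DMAP) gives the C2 acetate of 13, F4.
- OsO4/TMEDA at −78 °C, directed by the 6β-OH, gives the cyclic 4β,5β-osmate ester F5 and, after aq. NaHSO3, the monocyclic 4β,5β,6β-triol F6.
- The second-generation Grubbs catalyst closes the cyclohexene to the bicyclic triol F7 (2α-OAc, 10α-O-(4-methoxybenzyl)).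
- MsCl/pyridine gives the 5β-mesylate F8.
- DDQ frees the C10 alcohol to give the 10α-alcohol F9.
- Acetylation of F9 (Ac2O, pyridine, DMAP) rejoins the route at 19.

**Further compounds**
F1 | step 14 | bis(trimethylsilyl) ether of the mesylate (C4 and C6 O-silylated 19) | C[Si](C)(C)O[C@]12CC(C)=C[C@@H](OC(C)=O)[C@@]1(C)[C@@H](OC(C)=O)C[C@@](O[Si](C)(C)C)(C(C)C)[C@@H]2OS(C)(=O)=O
F2 | step 14 | C4 O-trimethylsilyl ether of the ketone 20 | O=C1CC(C)=C[C@@H](OC(C)=O)[C@@]2(C)[C@@H](OC(C)=O)C[C@@](O[Si](C)(C)C)(C(C)C)[C@H]12
F3 | step 8 | C2 dimethyl(2-methylallyl)silyl ether of enone 11 | C=C[C@@H](OCc1ccc(OC)cc1)[C@@]1(C)[C@@H](O[Si](C)(C)CC(C)=C)CC(C(C)C)=CC1=O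
F4 | step 12 | C2 acetate of 13 | C=C[C@@H](OCc1ccc(OC)cc1)[C@@]1(C)[C@@H](OC(C)=O)CC(C(C)C)=C[C@@]1(O)CC(C)=C
F5 | step 12 | cyclic 4β,5β-osmate ester of F4 (TMEDA-ligated in the flask; drawn without the diamine) | C=C[C@@H](OCc1ccc(OC)cc1)[C@@]1(C)[C@@H](OC(C)=O)C[C@@](O[Os]2(=O)=O)(C(C)C)[C@H](O2)[C@@]1(O)CC(C)=C
F6 | step 12 | monocyclic 4β,5β,6β-triol (C2 acetate, C10 4-methoxybenzyl ether) | C=C[C@@H](OCc1ccc(OC)cc1)[C@@]1(C)[C@@H](OC(C)=O)C[C@@](O)(C(C)C)[C@H](O)[C@@]1(O)CC(C)=C
F7 | step 12 | bicyclic triol (2α-OAc, 10α-O-(4-methoxybenzyl)) | O[C@]12CC(C)=C[C@@H](OCc3ccc(OC)cc3)[C@@]1(C)[C@@H](OC(C)=O)C[C@@](O)(C(C)C)[C@@H]2O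
F8 | step 12 | 5β-mesylate of F7 | O[C@]12CC(C)=C[C@@H](OCc3ccc(OC)cc3)[C@@]1(C)[C@@H](OC(C)=O)C[C@@](O)(C(C)C)[C@@H]2OS(C)(=O)=O
F9 | step 12 | 10α-alcohol from F8 | O[C@]12CC(C)=C[C@@H](O)[C@@]1(C)[C@@H](OC(C)=O)C[C@@](O)(C(C)C)[C@@H]2OS(C)(=O)=O
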